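**Plan**

1. Retrosynthesis (labdane numbering): the acetate C–O bond is cut first, then C14–C15 and C13–C16 (back to a C13≡C14 alkyne, itself from a C13 aldehyde), then C5–H (back to a C5=C6 alkene), then C8–CH3 (back to a C8 ketone), and last C6–C7 and C9–C10 of ring B together.
2. Enabling feature: in ring B (C5–C10) the carbinol carbon C8 lies between C7 and C9, which are bonded to C6 and to the quaternary ring-fusion carbon C10. Ring B is therefore a cyclohexanone whose two α-carbons can join the formyl carbon and the β-carbon of the enal C6(=O)–C5=C10 of β-cyclocitral (ring A ready-made). C7–C8–C9 come from an acetoacetate that already carries C11–C13 on C9.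
3. Forward: ring A is bought. Ring B is made in one operation: asymmetric vinylogous aldol (C6–C7), a temporary δ-lactone through the C6 oxygen, a ring-contracting Carroll shift (C9–C10), and loss of the lactone carbonyl as CO2. Then follow C8 methylation, C5=C6 hydrogenation and completion of the side chain.
4. Stereochemistry: chiral catalyst → C6 (temporary) → C10 by [3,3] chirality transfer; C9 by protonation anti to the C10 methyl; C8 by equatorial methyl delivery (8-OH syn to C10–CH3); C5 by hydroxyl-directed hydrogenation (cis ring fusion); C13=C14 (E) by syn-carboalumination.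

Key step: step 3

Remark 1: ring atoms carry labdane numbers (C5/C10 ring fusion, C8 carbinol, C9 side-chain carbon, C11–C16 side chain). In the target, 5-H, 10-CH3, the C9 side chain and 8-OH all lie on one face of a cis-fused decalin, and the route is planned for that arrangement.

Remark 2: (S)-BINOL is assumed to direct the dienolate to the Si face of the formyl group, as with aryl and alkenyl aldehydes. Should the sense be the opposite, (R)-BINOL is used.

**Route**

Step 1
Reactants: 1 methyl acetoacetate; 2 2-(2-bromoethyl)-1,3-dioxolane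
Product: 3 methyl 2-acetyl-4-(1,3-dioxolan-2-yl)butanoate
Conditions: NaH, NaI (cat.), THF–DMF, 0 → 60 °C
Reagents that add atoms: none
Why: C-alkylation of the sodium enolate of a β-keto ester with a primary bromide (acetoacetic ester alkylation) should place the future C11–C13 chain, with C13 masked as an acetal, on the carbon that becomes C9.

Step 2
Reactants: 3 methyl 2-acetyl-4-(1,3-dioxolan-2-yl)butanoate
Product: 5 2-[2-(1,3-dioxolan-2-yl)ethyl]-1-methoxy-1,3-bis(trimethylsilyloxy)buta-1,3-diene, via silyl enol ether 4 (not isolated)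
Conditions: Et3N, TMSCl, hexane, rt; filtration, concentration; then LDA, THF, −78 °C; TMSCl
Reagents that add atoms: chlorotrimethylsilane, C[Si](C)(C)Cl
Why: O-silylation of the β-keto ester enol, then γ-deprotonation and O-silylation of the ester dienolate, is the standard two-stage preparation of a 1,3-bis(silyl enol ether), which reacts as an acetoacetate dianion equivalent at its terminal carbon.

Step 3
Reactants: 5 2-[2-(1,3-dioxolan-2-yl)ethyl]-1-methoxy-1,3-bis(trimethylsilyloxy)buta-1,3-diene; 6 β-cyclocitral (2,6,6-trimethylcyclohex-1-ene-1-carbaldehyde)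
Product: 11 (1R,8aR)-1-[2-(1,3-dioxolan-2-yl)ethyl]-5,5,8a-trimethyl-3,5,6,7,8,8a-hexahydronaphthalen-2(1H)-one, via bis-silyl aldol adduct 7 (not isolated), via hydroxy keto ester 8 (not isolated), via keto lactone 9 (not isolated), via keto acid 10 (not isolated)
Conditions: (S)-BINOL (20 mol %), Ti(OiPr)4 (20 mol %), 4 Å MS, THF, −78 °C → rt; then K2CO3, MeOH, 0 °C → rt; then AcOH, solvent change to xylenes, 140 °C
Reagents that add atoms: none
Why: Proposed new method: the chiral tetravalent-titanium BINOLate catalyses a vinylogous Mukaiyama aldol addition of the terminal CH2 of diene 5 (the future C7) to the Si face of the formyl carbon of 6 (the future C6), and methanolic K2CO3 then removes both silyl groups and lets the C6 oxygen attack the methyl ester, which closes the temporary δ-lactone 9 by a 6-exo-trig acyl substitution. On heating, the ester-enol form of 9 should undergo a [3,3]-sigmatropic (Carroll) shift in which the lactone α-carbon (C9) bonds to the ring-A alkene carbon C10 while the allylic C6–O bond breaks, so that the six-membered lactone contracts to carbocyclic ring B through a boat-like, bicyclo[2.2.2]octane-shaped transition state (a 6-endo closure with respect to the C5=C10 bond, which moves to C5=C6), and the β-keto acid 10 then loses CO2. The closest known reactions are the Carroll rearrangement of open-chain allyl β-keto esters and the ester-enolate Claisen ring contraction of 6-alkenyl lactones; their combination on a β-keto δ-lactone with a fully substituted alkene terminus is the untested part. The quaternary centre C10 is fixed by suprafacial transfer of chirality from the catalyst-made (S)-carbinol C6, because the tether allows only the transition state with C7 cis to C10, and C9 is fixed by protonation of the enol left by decarboxylation on the face opposite the axial C10 methyl group. The step needs attack by the terminal and not the central carbon of the dienolate (secured by the 1,3-bis(silyl enol ether)), 1,2- and not 1,4-addition (the β-carbon of 6 is fully substituted and 6 has no α-hydrogen), and rearrangement instead of ionisation and elimination of the allylic ester (the lactone holds C9 within reach of C10 and its s-trans ester geometry excludes syn-elimination).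

Step 4
Reactants: 11 (1R,8aR)-1-[2-(1,3-dioxolan-2-yl)ethyl]-5,5,8a-trimethyl-3,5,6,7,8,8a-hexahydronaphthalen-2(1H)-one
Product: 12 (1R,2S,8aR)-1-[2-(1,3-dioxolan-2-yl)ethyl]-2,5,5,8a-tetramethyl-1,2,3,5,6,7,8,8a-octahydronaphthalen-2-ol
Conditions: CeCl3 (dried), MeLi, THF, −78 °C; aq. NH4Cl
Reagents that add atoms: methyllithium, [Li]C
Why: the weakly basic organocerium reagent should add to the enolisable β,γ-unsaturated ketone (1,2-addition of an organocerium reagent) along the equatorial trajectory on the α face, because the axial trajectory on the β face is closed by the axial C10 methyl group and the neighbouring β side chain, which places the new 8-OH axial and syn to the C10 methyl group.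

Step 5
Reactants: 12 (1R,2S,8aR)-1-[2-(1,3-dioxolan-2-yl)ethyl]-2,5,5,8a-tetramethyl-1,2,3,5,6,7,8,8a-octahydronaphthalen-2-ol
Product: 13 (1R,2S,4aR,8aS)-1-[2-(1,3-dioxolan-2-yl)ethyl]-2,5,5,8a-tetramethyldecahydronaphthalen-2-ol
Conditions: [Ir(cod)(PCy3)(py)]PF6 (10 mol %), H2 (1 atm), CH2Cl2, rt
Reagents that add atoms: none
Why: in this hydroxyl-directed homogeneous hydrogenation the axial homoallylic 8-OH should bind the cationic iridium catalyst and deliver both hydrogens to the face of the C5=C6 alkene that carries the hydroxyl group, which sets 5-H syn to 8-OH and to the C10 methyl group, that is, the cis ring fusion.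

Step 6
Reactants: 13 (1R,2S,4aR,8aS)-1-[2-(1,3-dioxolan-2-yl)ethyl]-2,5,5,8a-tetramethyldecahydronaphthalen-2-ol
Product: 14 3-[(1R,2S,4aR,8aS)-2-hydroxy-2,5,5,8a-tetramethyldecahydronaphthalen-1-yl]propanal (in equilibrium with its six-membered lactol)
Conditions: PPTS (cat.), acetone–H2O (5:1), 60 °C
Reagents that add atoms: water, O
Why: mild acid-catalysed acetal hydrolysis should free the C13 aldehyde, which is held as its lactol with the 8-OH, under conditions too weak to ionise the tertiary alcohol.

Step 7
Reactants: 14 3-[(1R,2S,4aR,8aS)-2-hydroxy-2,5,5,8a-tetramethyldecahydronaphthalen-1-yl]propanal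
Product: 15 (1R,2S,4aR,8aS)-1-(but-3-yn-1-yl)-2,5,5,8a-tetramethyldecahydronaphthalen-2-ol
Conditions: dimethyl (1-diazo-2-oxopropyl)phosphonate, K2CO3, MeOH, 0 °C → rt
Reagents that add atoms: dimethyl (1-diazo-2-oxopropyl)phosphonate, CC(=O)C(=[N+]=[N-])P(=O)(OC)OC
Why: in the Ohira–Bestmann homologation the lactol opens under the basic conditions and the aldehyde should be converted into the terminal alkyne C13≡C14 without touching any stereocentre.

Step 8
Reactants: 15 (1R,2S,4aR,8aS)-1-(but-3-yn-1-yl)-2,5,5,8a-tetramethyldecahydronaphthalen-2-ol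
Product: 17 (1R,2S,4aR,8aS)-1-[(3E)-5-hydroxy-3-methylpent-3-en-1-yl]-2,5,5,8a-tetramethyldecahydronaphthalen-2-ol, via alkenylalane 16 (not isolated)
Conditions: AlMe3 (3.5 equiv), Cp2ZrCl2 (0.3 equiv), CH2Cl2, 0 °C → rt; then (CH2O)n, THF, rt; aq. HCl (1 M), 0 °C
Reagents that add atoms: trimethylaluminium, C[Al](C)C; paraformaldehyde (as formaldehyde), C=O
Why: zirconium-catalysed syn-carboalumination of the terminal alkyne (Negishi carboalumination) places methyl on C13 and aluminium on C14 cis to each other, and trapping of the alkenylalane with formaldehyde with retention should give only the (E)-allylic alcohol, the tertiary hydroxyl being carried as its aluminium alkoxide.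

Step 9
Reactants: 17 (1R,2S,4aR,8aS)-1-[(3E)-5-hydroxy-3-methylpent-3-en-1-yl]-2,5,5,8a-tetramethyldecahydronaphthalen-2-ol
Product: 18 (2E)-5-[(1R,2S,4aR,8aS)-2-hydroxy-2,5,5,8a-tetramethyldecahydronaphthalen-1-yl]-3-methylpent-2-en-1-yl acetate (the target)
Conditions: Ac2O, pyridine, CH2Cl2, 0 °C → rt
Reagents that add atoms: acetic anhydride, CC(=O)OC(C)=O
Why: acylation with Ac2O and pyridine (no acyl-transfer catalyst) should acetylate the primary allylic alcohol only, because the hindered axial tertiary 8-OH does not react under these conditions.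

**Compound list**

1 | methyl acetoacetate (methyl 3-oxobutanoate) | CC(=O)CC(=O)OC | starting material
2 | 2-(2-bromoethyl)-1,3-dioxolane | BrCCC1OCCO1 | starting material
3 | methyl 2-acetyl-4-(1,3-dioxolan-2-yl)butanoate (racemic, the centre is lost in step 2) | CC(=O)C(CCC1OCCO1)C(=O)OC | intermediate
4 | methyl (2Z)-2-[2-(1,3-dioxolan-2-yl)ethyl]-3-(trimethylsilyloxy)but-2-enoate (not isolated; geometry as expected, immaterial) | C/C(O[Si](C)(C)C)=C(\CCC1OCCO1)C(=O)OC | intermediate
5 | 2-[2-(1,3-dioxolan-2-yl)ethyl]-1-methoxy-1,3-bis(trimethylsilyloxy)buta-1,3-diene (ketene acetal geometry not defined, immaterial) | C=C(O[Si](C)(C)C)C(CCC1OCCO1)=C(OC)O[Si](C)(C)C | intermediate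
6 | β-cyclocitral (2,6,6-trimethylcyclohex-1-ene-1-carbaldehyde) | CC1=C(C=O)C(C)(C)CCC1 | starting material
7 | methyl (5S)-2-[2-(1,3-dioxolan-2-yl)ethyl]-3,5-bis(trimethylsilyloxy)-5-(2,6,6-trimethylcyclohex-1-en-1-yl)pent-2-enoate (not isolated; enol ether geometry not defined) | COC(=O)C(CCC1OCCO1)=C(O[Si](C)(C)C)C[C@H](O[Si](C)(C)C)C1=C(C)CCCC1(C)C | intermediate
8 | methyl (5S)-2-[2-(1,3-dioxolan-2-yl)ethyl]-5-hydroxy-3-oxo-5-(2,6,6-trimethylcyclohex-1-en-1-yl)pentanoate (not isolated; epimers at C2) | COC(=O)C(CCC1OCCO1)C(=O)C[C@H](O)C1=C(C)CCCC1(C)C | intermediate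
9 | (6S)-3-[2-(1,3-dioxolan-2-yl)ethyl]-4-hydroxy-6-(2,6,6-trimethylcyclohex-1-en-1-yl)-5,6-dihydro-2H-pyran-2-one (enol form of the β-keto δ-lactone; not isolated) | O=C1O[C@H](C2=C(C)CCCC2(C)C)CC(O)=C1CCC1OCCO1 | intermediate
10 | (1S,8aS)-1-[2-(1,3-dioxolan-2-yl)ethyl]-5,5,8a-trimethyl-2-oxo-1,2,3,5,6,7,8,8a-octahydronaphthalene-1-carboxylic acid (not isolated) | O1CCOC1CC[C@]2(C(=O)O)[C@@]3(C)CCCC(C)(C)C3=CCC2=O | intermediate
11 | (1R,8aR)-1-[2-(1,3-dioxolan-2-yl)ethyl]-5,5,8a-trimethyl-3,5,6,7,8,8a-hexahydronaphthalen-2(1H)-one | O1CCOC1CC[C@@H]2[C@@]3(C)CCCC(C)(C)C3=CCC2=O | intermediate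
12 | (1R,2S,8aR)-1-[2-(1,3-dioxolan-2-yl)ethyl]-2,5,5,8a-tetramethyl-1,2,3,5,6,7,8,8a-octahydronaphthalen-2-ol | O1CCOC1CC[C@@H]2[C@@]3(C)CCCC(C)(C)C3=CC[C@]2(C)O | intermediate
13 | (1R,2S,4aR,8aS)-1-[2-(1,3-dioxolan-2-yl)ethyl]-2,5,5,8a-tetramethyldecahydronaphthalen-2-ol | O1CCOC1CC[C@@H]2[C@@]3(C)CCCC(C)(C)[C@H]3CC[C@]2(C)O | intermediate
14 | 3-[(1R,2S,4aR,8aS)-2-hydroxy-2,5,5,8a-tetramethyldecahydronaphthalen-1-yl]propanal (open form; equilibrates with the lactol formed by the 8-OH) | O=CCC[C@@H]1[C@@]2(C)CCCC(C)(C)[C@H]2CC[C@]1(C)O | intermediate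
15 | (1R,2S,4aR,8aS)-1-(but-3-yn-1-yl)-2,5,5,8a-tetramethyldecahydronaphthalen-2-ol | C#CCC[C@@H]1[C@@]2(C)CCCC(C)(C)[C@H]2CC[C@]1(C)O | intermediate
16 | (E)-alkenyldimethylalane of 15: dimethylaluminium on C14 cis to the new C13 methyl, 8-oxygen as its dimethylaluminium alkoxide (not isolated) | C[Al](C)/C=C(\C)CC[C@@H]1[C@@]2(C)CCCC(C)(C)[C@H]2CC[C@]1(C)O[Al](C)C | intermediate
17 | (1R,2S,4aR,8aS)-1-[(3E)-5-hydroxy-3-methylpent-3-en-1-yl]-2,5,5,8a-tetramethyldecahydronaphthalen-2-ol | OC/C=C(\C)CC[C@@H]1[C@@]2(C)CCCC(C)(C)[C@H]2CC[C@]1(C)O | intermediate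
18 | (2E)-5-[(1R,2S,4aR,8aS)-2-hydroxy-2,5,5,8a-tetramethyldecahydronaphthalen-1-yl]-3-methylpent-2-en-1-yl acetate | CC(=O)OC/C=C(\C)CC[C@@H]1[C@@]2(C)CCCC(C)(C)[C@H]2CC[C@]1(C)O | target

Total step count: 9
Longest linear sequence: 9 steps (1 → 18; β-cyclocitral 6 enters at step 3)

**Steps most likely to fail**

1. Step 3 (proposed new method). The thermal stage may be diverted into ionisation of the allylic C6–O bond and elimination towards C7, which would give an open-chain dienone. The sigmatropic shift may also be too slow at the fully substituted terminus C10. Slow addition to the hindered formyl group would lower the optical purity carried into C10.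
   Fallback (known chemistry; sets out from 5 and 6, returns at 11): the aldol stage is run alone, the adduct 7 is desilylated with aqueous citric acid, and the hydroxy keto ester 8 is isolated. Acylation of its carbinol (ClCO2Me, pyridine, CH2Cl2, 0 °C) gives the allylic methyl carbonate F1. Zerovalent palladium (Pd2(dba)3, PPh3, THF, rt to 60 °C) ionises the carbonate with inversion, and the β-keto ester carbon closes ring B at the far allyl terminus C10 anti to the metal (intramolecular Tsuji–Trost allylation). The net retention keeps the C6-to-C10 transfer of chirality, and syn–anti equilibration of the allyl unit through its C6 σ-form does not change this sense. The product is the bicyclic keto ester F2. Krapcho demethoxycarbonylation (LiCl, wet DMSO, 150 °C) then gives 11.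

2. Step 5. The hydroxyl-bound catalyst must reach the alkene face that is flanked by the C10 methyl and the axial C4 methyl group. Turnover may be slow, and hydrogen may instead be delivered undirected from the open face, which would give the trans-fused isomer (poor facial selectivity).
   Fallback (sets out from 12, returns at 13): allylic oxidation of the only allylic methylene, C7 (CrO3·3,5-dimethylpyrazole, CH2Cl2, −20 °C), gives the enone F3. Condensation with TsNHNH2 (EtOH, 60 °C) gives the tosylhydrazone F4. Reduction with catecholborane (CHCl3, 0 °C), then NaOAc·3H2O at reflux, should deliver hydride to C7 axially from the α face. The allylic diazene so formed loses N2 in a retro-ene shift that places its hydrogen on C5 on the β face while the alkene moves to C6=C7; this is the reductive 1,3-transposition that turns steroidal 4-en-3-one tosylhydrazones into 5β-3-enes. The product is the cis-fused alkene F5. Hydrogenation of this disubstituted alkene (H2, Pd/C, EtOAc) gives 13.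

3. Step 4. The organometallic may deprotonate C7 (α to the carbonyl and allylic) instead of adding, or may add from the β face (poor facial selectivity).
   Fallback (sets out from 11, returns at 12): Corey–Chaykovsky methylenation with dimethylsulfoxonium methylide (Me3S(O)I, NaH, DMSO, rt), whose reversible addition favours the equatorial (α) C–C bond, gives the spiro-epoxide F6 with the oxygen axial on the β face. LiEt3BH (THF, 0 °C) opens the epoxide at its CH2 terminus and gives 12.

**Further compounds**

F1 | step 3 | methyl (5S)-2-[2-(1,3-dioxolan-2-yl)ethyl]-5-(methoxycarbonyloxy)-3-oxo-5-(2,6,6-trimethylcyclohex-1-en-1-yl)pentanoate | COC(=O)C(CCC1OCCO1)C(=O)C[C@H](OC(=O)OC)C1=C(C)CCCC1(C)C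
F2 | step 3 | methyl (8aS)-1-[2-(1,3-dioxolan-2-yl)ethyl]-5,5,8a-trimethyl-2-oxo-1,2,3,5,6,7,8,8a-octahydronaphthalene-1-carboxylate (C1 epimers) | O1CCOC1CCC2(C(=O)OC)[C@@]3(C)CCCC(C)(C)C3=CCC2=O
F3 | step 5 | 7-oxo derivative of 12 (C5=C6–C7=O enone, labdane numbering) | O1CCOC1CC[C@@H]2[C@@]3(C)CCCC(C)(C)C3=CC(=O)[C@]2(C)O
F4 | step 5 | 4-methylbenzenesulfonylhydrazone of F3 (C=N geometry not defined) | O1CCOC1CC[C@@H]2[C@@]3(C)CCCC(C)(C)C3=CC(=NNS(=O)(=O)c4ccc(C)cc4)[C@]2(C)O
F5 | step 5 | cis-fused C6=C7 alkene (13 with a C6=C7 double bond, 5-H syn to the C10 methyl group) | O1CCOC1CC[C@@H]2[C@@]3(C)CCCC(C)(C)[C@H]3C=C[C@]2(C)O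
F6 | step 4 | spiro-oxirane at C8 of 11 (oxygen on the face of the C10 methyl group, CH2 on the opposite face) | O1CCOC1CC[C@@H]2[C@@]3(C)CCCC(C)(C)C3=CC[C@@]24CO4
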